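## The problem

The target 18 is a constitutionally symmetric 2,2'-binaphthyl. Each half is a naphthalene with 1-OH and 4-OMe on ring A (C1 to C4, C4a, C8a) and 5-OH and 7-CH3 on ring B (C4a, C5 to C8, C8a); the halves are joined at C2, ortho to the C1 hydroxyl. There is no stereocentre, and the C2–C2' axis has only one oxygen and one hydrogen as ortho neighbours on each ring, so nothing has to be controlled stereochemically; any sp3 centre made on the way only has to be erased. The difficulties are regiochemical: three oxygens per half in two states (free at C1 and C5, methylated at C4), the peri pair 4-OMe/5-OH, and the meta relationship of 5-OH and 7-CH3, which substitution chemistry on a naphthalene does not deliver. Ring A is a hydroquinone monomethyl ether (a 4-methoxy-1-naphthol), easily oxidised, above all as its phenoxide, so the free tetrol should be released last under neutral, reducing conditions; the peri methyl ether is also exposed to chelating Lewis acids once 5-OH is free. The symmetry means that both halves can come from one monomer and that the C2–C2' bond can be made by joining an aryl bromide to its own boronate, but every operation after that union has to succeed twice in one molecule. The feature that opens the key step is that C4a, C5, C7, C8 and C8a of each half are the ring atoms of a 2-methylindan-1-one (C5 the carbonyl carbon on C4a, C7 the methyl-bearing α-carbon, C8 the benzylic CH2 on C8a). The sixth atom, C6, is missing exactly between the oxygen-bearing and the methyl-bearing carbon, where a dihalocarbene can be inserted through the enol ether.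

## Retrosynthesis

**18 from 17.** The end game is fixed first. The C1 phenols are carried as benzyl ethers and C6 carries bromine, so one hydrogenolysis cleaves two C6–Br and two O–CH2Ph bonds. Acetal or silyl protection would end with acid or fluoride on the oxidation-prone tetrol; hydrogenolysis ends neutral and reducing. 17 is no simpler in skeleton, but it is the direct product of the ring expansion. The forward step has to debrominate a position flanked by OH and CH3 without stalling at the benzyl ethers.

**17 from 13 and 14 (key disconnection).** In each half C5–C6 and C6–C7 are cut and C5–C7 is reconnected. Ring B contracts to the cyclopentene of a 3-siloxy-2-methylindene, and C6 becomes bromoform 14. Cutting ring B elsewhere, or building ring A, raises the question of which end of an unsymmetrical partner goes where. Here the methyl group already sits on C7 and the oxygen on C5, and the five-membered ketone behind 13 comes from a ring closure with only one possible site. The precursor 13 has two ring atoms and two bromines fewer and no stereocentre. The forward reaction must deliver the carbene to the enol ether π bond only.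

**13 from 12.** Only the two O–Si bonds are cut. Each ketone has a single α-hydrogen, so one enol ether per half is possible and the two methyl-bearing stereocentres of 12 disappear.

**12 from 10 and 11, and 11 from 10.** The C2–C2' bond is cut to the aryl bromide 10 and its pinacol boronate 11, and 11 is traced back to 10 by exchange of boron for bromine. Both partners come from one compound, so the coupling has no cross-selectivity to manage and can only give the symmetric dimer. Placing the union this late has three merits over dimerising at the aldehyde stage:
- every carbon–carbon bond of the five-membered ring is made on a monomer with a single reacting site;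
- the coupling partners are electron-rich benzyloxy arenes that carry neither an aldehyde nor an aryl sulfonate through hot aqueous base;
- the dimer 12, a diastereomer mixture, is carried through one step only before its stereocentres vanish.

An oxidative dimerisation of a para-methoxylated phenol would need no halogen or boron but runs through a radical coupling with C–C versus C–O selectivity to control. Each partner has half the atoms of 12.

**10 from 9 and 9 from 8.** The O-benzyl bond is cut, then the phenol is re-masked as a tosylate. The exchange costs two steps but removes a real weakness. An ether oxygen ortho to the acylating side chain can attack the activated acyl group through a six-membered ring, and a benzyl ether would then lose its benzyl group and end as a dihydrocoumarin. A sulfonate oxygen is not nucleophilic and is stable to Lewis acid. The sulfonate in turn cannot be carried to the end, since its removal needs hydroxide, which the final tetrol and the alkoxide-mediated key step would not tolerate. The forward steps are a hydroxide cleavage of an aryl sulfonate and a phenol benzylation.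

**8 from 7.** The C4a–C5 bond is cut (Friedel–Crafts acylation). The acyl donor is a 5-benzyl-5-methyl Meldrum's acid, not a free acid or acid chloride: it acylates under catalytic Lewis acid, releases only acetone and CO2, and needs no ester hydrolysis that would endanger the tosylate. Only one position ortho to the benzylic carbon is free (C4a), and it is activated by the neighbouring methoxy group.

**7 from 6, and 6 from 3 and 4.** The C7–CH3 bond is cut, then the C7–C8 bond; the aldehyde carbon of 3 becomes C8 and C5 of Meldrum's acid 4 becomes C7. An olefination with a phosphonopropionate followed by hydrogenation and saponification reaches the same acid oxidation level in one more step, with a hydrogenation that threatens the aryl bromide and a hydroxide treatment that the tosylate would not tolerate. The forward reactions are a reductive Knoevenagel alkylation and a C-methylation.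

**3 from 2 and 2 from 1.** The O–S and the C–Br bonds are cut. The free phenol of commercial 1 directs bromine to its only open ortho position, the future C2.

## Roads not taken

**Alternative 1:** Both rings A are cut across C1–C8a and C4–C4a. Forward, two molecules of 3-(methoxymethoxy)-5-methylbenzyne A2 would add across the α-carbons of each ring of 5,5'-dimethoxy-3,3'-bifuran A1, and the oxygen bridges would open towards the methoxy-bearing carbon to give the bis-MOM ether A3. The merit is convergence: ring A arises with OH and OMe already differentiated, and only acetal cleavage remains. The weak points are three. A1 is a bis(2-alkoxyfuran), an acid-labile ketene-acetal-like diene with no obvious preparation. Each aryne addition has a regiochemical choice; the polarisation of a 3-alkoxyaryne favours the wanted orientation, but such selectivities are rarely complete and the error is taken twice. The naphthol freed by the first addition is itself a nucleophile for the second aryne. If A1 were at hand this road would be clearly shorter than the chosen one. The chosen plan sets against that a key step with no regiochemical choice and stable, ordinary intermediates throughout.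

**Alternative 2:** Both rings A are cut at C1–C2, C3–C4 and C1–C8a. Forward, two equivalents of the zerovalent chromium carbene complex A4 would react with buta-1,3-diyne A5 in a double Dötz benzannulation to give the dibenzyl ether A6, with C1 coming from CO. The merits are real: the 1-OH/4-OMe differentiation is built into the mechanism, terminal alkynes place their substituent next to the new phenol (hence the C2–C2' link), and the route is the shortest of all. The weak points are the handling of A5, an explosive gas, and an ortho-benzyloxy group on the carbene aryl that can chelate chromium and divert the annulation. The second annulation must also take place on an alkyne flanked by a free ortho-naphthol, which can close to a furan instead, and the step needs stoichiometric chromium and delivers air-sensitive 4-methoxy-1-naphthols. In step count this road is better; the chosen plan offers reagents that scale, no toxic metal in stoichiometric amount, and a ring-forming step whose mode of failure is over-reaction, not a change of skeleton.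

**Alternative 3:** Ring B is cut at C5–C6. Forward, LiN(i-Pr)2 would deprotonate the benzylic, allylic C8 methylene of the bis(ortho-methallyl benzamide) A7, and the allyl anion would attack the neighbouring diethylamide through its terminal carbon to give the bis-MOM ether A8 after loss of diethylamide and enolisation. This is well-precedented carbanion chemistry, the amide can first direct the metalation that installs the methallyl group, and, like the chosen plan, it fixes 5-OH and 7-CH3 without ambiguity. It also needs no protecting-group exchange and is probably a few steps shorter than the twelve of the chosen plan. Its weak points are the assembly of a biaryl whose rings are each pentasubstituted, with the methallyl group wedged between amide and acetal, and the need to form and cyclise two carbanions in one molecule in competition with isomerisation of the methallyl double bond into conjugation. It also ends with an acidic acetal cleavage on the oxidation-prone tetrol. The chosen plan sets against the shorter sequence its neutral hydrogenolytic end game and a ring-forming step run at low temperature without stoichiometric strong base acting on the substrate.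

Key step: step 11

Assumption: rotation about the C2–C2' biaryl bond is taken to be fast at room temperature, so no axial descriptor is used; compounds 8 to 11 are racemic and 12 is a mixture of diastereomers at its two methyl-bearing carbons, which become sp2 in step 10.

## Route

Step 1
Reactants: 1 2-hydroxy-5-methoxybenzaldehyde
Product: 2 3-bromo-2-hydroxy-5-methoxybenzaldehyde
Conditions: Br2 (1.05 equiv), NaOAc, AcOH, rt
Reagents that add atoms: bromine, BrBr
Why: Electrophilic aromatic bromination; the free phenol directs to its only open ortho position (its para position carries OMe), which is also meta to the formyl group, so the future C2 is the one activated site.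

Step 2
Reactants: 2 3-bromo-2-hydroxy-5-methoxybenzaldehyde
Product: 3 2-bromo-6-formyl-4-methoxyphenyl 4-methylbenzenesulfonate
Conditions: TsCl, Et3N, DMAP (cat.), CH2Cl2, 0 °C to rt
Reagents that add atoms: 4-methylbenzenesulfonyl chloride, Cc1ccc(cc1)S(=O)(=O)Cl
Why: Sulfonylation of a phenol under nucleophilic catalysis; the tosylate is chosen because its oxygen is non-nucleophilic and acid-stable, which the Friedel–Crafts step 5 requires.

Step 3
Reactants: 3 2-bromo-6-formyl-4-methoxyphenyl 4-methylbenzenesulfonate; 4 2,2-dimethyl-1,3-dioxane-4,6-dione (Meldrum's acid)
Product: 6 2-bromo-6-[(2,2-dimethyl-4,6-dioxo-1,3-dioxan-5-yl)methyl]-4-methoxyphenyl 4-methylbenzenesulfonate, via arylidene Meldrum's acid 5 (not isolated)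
Conditions: Hantzsch ester (1.1 equiv), L-proline (20 mol%), EtOH, rt
Reagents that add atoms: none
Why: Three-component reductive alkylation: amine-catalysed Knoevenagel condensation of the aldehyde with one molecule of 4 gives the arylidene 5, whose strongly electrophilic C=C bond takes hydride from the Hantzsch ester in situ, which also prevents a second Meldrum's acid from adding; the aryl bromide and the sulfonate are not reducible under these conditions.

Step 4
Reactants: 6 2-bromo-6-[(2,2-dimethyl-4,6-dioxo-1,3-dioxan-5-yl)methyl]-4-methoxyphenyl 4-methylbenzenesulfonate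
Product: 7 2-bromo-4-methoxy-6-[(2,2,5-trimethyl-4,6-dioxo-1,3-dioxan-5-yl)methyl]phenyl 4-methylbenzenesulfonate
Conditions: MeI (1.5 equiv), K2CO3 (1.5 equiv), DMF, rt
Reagents that add atoms: iodomethane, CI
Why: C-Alkylation of the acidic monosubstituted Meldrum's acid under carbonate base; it installs the future 7-methyl group and makes the acyl donor non-enolisable, which favours the acylation that follows.

Step 5
Reactants: 7 2-bromo-4-methoxy-6-[(2,2,5-trimethyl-4,6-dioxo-1,3-dioxan-5-yl)methyl]phenyl 4-methylbenzenesulfonate
Product: 8 5-bromo-7-methoxy-2-methyl-1-oxo-2,3-dihydro-1H-inden-4-yl 4-methylbenzenesulfonate (racemic)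
Conditions: Sc(OTf)3 (15 mol%), MeNO2, 100 °C
Reagents that add atoms: none
Why: Lewis-acid-catalysed intramolecular Friedel–Crafts acylation by a quaternised Meldrum's acid with loss of acetone and CO2; the only free position ortho to the benzylic carbon is C4a, ortho to the methoxy group and para to bromine, and the sulfonate oxygen cannot compete as a nucleophile. The methyl-bearing stereocentre forms as a racemate and is removed in step 10.

Step 6
Reactants: 8 5-bromo-7-methoxy-2-methyl-1-oxo-2,3-dihydro-1H-inden-4-yl 4-methylbenzenesulfonate
Product: 9 5-bromo-4-hydroxy-7-methoxy-2-methyl-2,3-dihydro-1H-inden-1-one (racemic)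
Conditions: KOH (5 equiv), MeOH–THF–H2O, 60 °C, argon; then 1 M HCl
Reagents that add atoms: none
Why: Alkaline S–O cleavage of an aryl sulfonate by hydroxide; the aryl bromide is inert to hydroxide at this temperature, the ketone is only enolised reversibly at an already racemic carbon, and exclusion of air protects the electron-rich phenoxide.

Step 7
Reactants: 9 5-bromo-4-hydroxy-7-methoxy-2-methyl-2,3-dihydro-1H-inden-1-one
Product: 10 4-(benzyloxy)-5-bromo-7-methoxy-2-methyl-2,3-dihydro-1H-inden-1-one (racemic)
Conditions: BnBr (1.2 equiv), K2CO3 (1.5 equiv), DMF, rt
Reagents that add atoms: benzyl bromide, BrCc1ccccc1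
Why: Williamson ether synthesis; carbonate deprotonates the phenol but not the ketone α-carbon, so only O-benzylation occurs.

Step 8
Reactants: 10 4-(benzyloxy)-5-bromo-7-methoxy-2-methyl-2,3-dihydro-1H-inden-1-one
Product: 11 4-(benzyloxy)-7-methoxy-2-methyl-5-(4,4,5,5-tetramethyl-1,3,2-dioxaborolan-2-yl)-2,3-dihydro-1H-inden-1-one (racemic)
Conditions: B2pin2 (1.2 equiv), PdCl2(dppf) (3 mol%), KOAc (3 equiv), 1,4-dioxane, 90 °C
Reagents that add atoms: bis(pinacolato)diboron, CC1(C)OB(OC1(C)C)B1OC(C)(C)C(C)(C)O1
Why: Miyaura borylation of an aryl bromide; acetate is basic enough to assist transmetalation from the diboron reagent but too weak to drive Suzuki coupling of the product with unreacted bromide, and the ketone and the benzyl ether are inert to this catalyst.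

Step 9
Reactants: 10 4-(benzyloxy)-5-bromo-7-methoxy-2-methyl-2,3-dihydro-1H-inden-1-one; 11 4-(benzyloxy)-7-methoxy-2-methyl-5-(4,4,5,5-tetramethyl-1,3,2-dioxaborolan-2-yl)-2,3-dihydro-1H-inden-1-one
Product: 12 4,4'-bis(benzyloxy)-7,7'-dimethoxy-2,2'-dimethyl-2,2',3,3'-tetrahydro-1H,1'H-[5,5'-biindene]-1,1'-dione (diastereomer mixture)
Conditions: PdCl2(dppf) (5 mol%), 2 M aq. K2CO3, 1,4-dioxane, 85 °C
Reagents that add atoms: none
Why: Suzuki–Miyaura coupling of one equivalent of bromide with one equivalent of its own boronate; the new biaryl bond has only one benzyloxy group ortho on each ring and forms readily, and aqueous carbonate is too weak a base for palladium-catalysed α-arylation of the ketone to compete. Two racemic partners give a diastereomer mixture, which converges in step 10.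

Step 10
Reactants: 12 4,4'-bis(benzyloxy)-7,7'-dimethoxy-2,2'-dimethyl-2,2',3,3'-tetrahydro-1H,1'H-[5,5'-biindene]-1,1'-dione
Product: 13 7,7'-bis(benzyloxy)-4,4'-dimethoxy-2,2'-dimethyl-3,3'-bis[(trimethylsilyl)oxy]-1H,1'H-6,6'-biindene
Conditions: TMSOTf (2.6 equiv), Et3N (4 equiv), CH2Cl2, 0 °C; non-aqueous work-up, used directly
Reagents that add atoms: trimethylsilyl trifluoromethanesulfonate, C[Si](C)(C)OS(=O)(=O)C(F)(F)F
Why: Soft enolisation with a silyl triflate and an amine base; each ketone has a single α-hydrogen (on C7), so one tetrasubstituted silyl enol ether forms per half and both methyl-bearing stereocentres become sp2.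

Step 11
Reactants: 13 7,7'-bis(benzyloxy)-4,4'-dimethoxy-2,2'-dimethyl-3,3'-bis[(trimethylsilyl)oxy]-1H,1'H-6,6'-biindene; 14 bromoform
Product: 17 1,1'-bis(benzyloxy)-6,6'-dibromo-4,4'-dimethoxy-7,7'-dimethyl-[2,2'-binaphthalene]-5,5'-diol, via bis(dibromosiloxycyclopropane) adduct 15 (not isolated), via bis(6-bromo-8H-naphthalen-5-one) 16 (not isolated)
Conditions: CHBr3 (2.4 equiv), KOt-Bu (2.6 equiv), toluene–hexane, −30 °C to rt; then 1 M HCl, THF, rt
Reagents that add atoms: none
Why: KOt-Bu deprotonates bromoform 14, and loss of bromide gives singlet dibromocarbene, which adds in a concerted [2+1] fashion to the C5=C7 enol ether bond of each indene unit to give the bis(gem-dibromo siloxycyclopropane) 15. In this strained benzo-fused bicyclo[3.1.0]hexane the bromide syn to the five-membered ring ionises with concerted disrotatory cyclopropyl-to-allyl cleavage of the shared C5–C7 bond, assisted by the siloxy oxygen; after loss of the silyl group this leaves the 6-bromo-8H-naphthalen-5-one 16, with C6 now bonded to C5 and C7. Enolisation towards the benzylic C8 then aromatises ring B to the 6-bromo-5-naphthol. The closest known reaction type is the dihalocarbene ring expansion of cyclic trimethylsilyl enol ethers to 2-halo-2-enones, which with indan-1-one enol ethers gives 2-halo-1-naphthols. Each ring B is therefore closed by ring expansion (three-membered ring formation followed by 2π-electrocyclic opening), not by a cyclisation with a choice of site, so the methyl group stays on C7 and the oxygen on C5, peri to 4-OMe. The cyclopropane carbons of 15 are transient stereocentres and none survives. The step needs chemoselectivity for the enol ether over the dialkoxyarenes, the benzylic ether C–H bonds and the naphthol product (Reimer–Tiemann-type attack at C8). The tetrasubstituted, aryl-conjugated silyl enol ether is by far the most nucleophilic π bond, the carbene is generated in slight excess only and at low temperature, and the hydrocarbon medium keeps KOt-Bu largely undissolved, which also limits alkoxide attack on silicon.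

Step 12
Reactants: 17 1,1'-bis(benzyloxy)-6,6'-dibromo-4,4'-dimethoxy-7,7'-dimethyl-[2,2'-binaphthalene]-5,5'-diol
Product: 18 4,4'-dimethoxy-7,7'-dimethyl-[2,2'-binaphthalene]-1,1',5,5'-tetrol
Conditions: H2 (1 atm), 10% Pd on carbon, NaOAc (2.5 equiv), EtOAc–MeOH, rt; work-up under argon
Reagents that add atoms: none
Why: Heterogeneous catalytic hydrogenolysis cleaves both aryl C–Br bonds and both benzylic C–O bonds; NaOAc takes up HBr, and an amine base is avoided because amines retard benzyl ether hydrogenolysis on palladium. The neutral, reducing medium protects the hydroquinone monoether.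

## Compound list

1 | 2-hydroxy-5-methoxybenzaldehyde | COc1ccc(O)c(C=O)c1 | starting material
2 | 3-bromo-2-hydroxy-5-methoxybenzaldehyde | COc1cc(Br)c(O)c(C=O)c1 | intermediate
3 | 2-bromo-6-formyl-4-methoxyphenyl 4-methylbenzenesulfonate | COc1cc(Br)c(OS(=O)(=O)c2ccc(C)cc2)c(C=O)c1 | intermediate
4 | 2,2-dimethyl-1,3-dioxane-4,6-dione (Meldrum's acid) | CC1(C)OC(=O)CC(=O)O1 | starting material
5 | 2-bromo-6-[(2,2-dimethyl-4,6-dioxo-1,3-dioxan-5-ylidene)methyl]-4-methoxyphenyl 4-methylbenzenesulfonate | COc1cc(Br)c(OS(=O)(=O)c2ccc(C)cc2)c(C=C2C(=O)OC(C)(C)OC2=O)c1 | intermediate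
6 | 2-bromo-6-[(2,2-dimethyl-4,6-dioxo-1,3-dioxan-5-yl)methyl]-4-methoxyphenyl 4-methylbenzenesulfonate | COc1cc(Br)c(OS(=O)(=O)c2ccc(C)cc2)c(CC2C(=O)OC(C)(C)OC2=O)c1 | intermediate
7 | 2-bromo-4-methoxy-6-[(2,2,5-trimethyl-4,6-dioxo-1,3-dioxan-5-yl)methyl]phenyl 4-methylbenzenesulfonate | COc1cc(Br)c(OS(=O)(=O)c2ccc(C)cc2)c(CC2(C)C(=O)OC(C)(C)OC2=O)c1 | intermediate
8 | 5-bromo-7-methoxy-2-methyl-1-oxo-2,3-dihydro-1H-inden-4-yl 4-methylbenzenesulfonate, racemic | COc1cc(Br)c(OS(=O)(=O)c2ccc(C)cc2)c2c1C(=O)C(C)C2 | intermediate
9 | 5-bromo-4-hydroxy-7-methoxy-2-methyl-2,3-dihydro-1H-inden-1-one, racemic | COc1cc(Br)c(O)c2c1C(=O)C(C)C2 | intermediate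
10 | 4-(benzyloxy)-5-bromo-7-methoxy-2-methyl-2,3-dihydro-1H-inden-1-one, racemic | COc1cc(Br)c(OCc2ccccc2)c2c1C(=O)C(C)C2 | intermediate
11 | 4-(benzyloxy)-7-methoxy-2-methyl-5-(4,4,5,5-tetramethyl-1,3,2-dioxaborolan-2-yl)-2,3-dihydro-1H-inden-1-one, racemic | COc1cc(B2OC(C)(C)C(C)(C)O2)c(OCc2ccccc2)c2c1C(=O)C(C)C2 | intermediate
12 | 4,4'-bis(benzyloxy)-7,7'-dimethoxy-2,2'-dimethyl-2,2',3,3'-tetrahydro-1H,1'H-[5,5'-biindene]-1,1'-dione, diastereomer mixture | COc1cc(-c2cc(OC)c3c(c2OCc2ccccc2)CC(C)C3=O)c(OCc2ccccc2)c2c1C(=O)C(C)C2 | intermediate
13 | 7,7'-bis(benzyloxy)-4,4'-dimethoxy-2,2'-dimethyl-3,3'-bis[(trimethylsilyl)oxy]-1H,1'H-6,6'-biindene | COc1cc(-c2cc(OC)c3c(c2OCc2ccccc2)CC(C)=C3O[Si](C)(C)C)c(OCc2ccccc2)c2c1C(O[Si](C)(C)C)=C(C)C2 | intermediate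
14 | bromoform | BrC(Br)Br | starting material
15 | bis-adduct of 13 in which a CBr2 unit bridges the siloxy-bearing and the methyl-bearing carbon of each indene unit (two 1,1-dibromo-1a-methyl-6b-(trimethylsilyloxy)-1,1a,6,6b-tetrahydrocyclopropa[a]indene units), diastereomer mixture | COc1cc(-c2cc(OC)c3c(c2OCc2ccccc2)CC2(C)C(Br)(Br)C32O[Si](C)(C)C)c(OCc2ccccc2)c2c1C1(O[Si](C)(C)C)C(Br)(Br)C1(C)C2 | intermediate
16 | 1,1'-bis(benzyloxy)-6,6'-dibromo-4,4'-dimethoxy-7,7'-dimethyl-8H,8'H-[2,2'-binaphthalene]-5,5'-dione | COc1cc(-c2cc(OC)c3c(c2OCc2ccccc2)CC(C)=C(Br)C3=O)c(OCc2ccccc2)c2c1C(=O)C(Br)=C(C)C2 | intermediate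
17 | 1,1'-bis(benzyloxy)-6,6'-dibromo-4,4'-dimethoxy-7,7'-dimethyl-[2,2'-binaphthalene]-5,5'-diol | COc1cc(-c2cc(OC)c3c(O)c(Br)c(C)cc3c2OCc2ccccc2)c(OCc2ccccc2)c2cc(C)c(Br)c(O)c12 | intermediate
18 | 4,4'-dimethoxy-7,7'-dimethyl-[2,2'-binaphthalene]-1,1',5,5'-tetrol | COc1cc(-c2cc(OC)c3c(O)cc(C)cc3c2O)c(O)c2cc(C)cc(O)c12 | target

## Step count and risk

Total: 12 steps. Longest linear sequence: 12 steps (from 1).

**Step 11 (key step).** Alkoxide may attack silicon before the carbene reaches the enol ether, returning the ketone or its C-alkylated enolate. The naphthol(ate) already formed in one half may also take up further carbene at C8 while the second half is still reacting. Fallback from 13: Furukawa-type Simmons–Smith cyclopropanation (Et2Zn, CH2I2, toluene) would give the bis(trimethylsiloxycyclopropane) F1. Oxidative ring opening with FeCl3 in DMF, through the alkoxy radical and cleavage of the shared C5–C7 bond, would give the bis(7-chloro-7-methyl-7,8-dihydro-6H-naphthalen-5-one) F2. Dehydrochlorination with NaOAc in MeOH, with spontaneous aromatisation, would give the bromine-free 1,1'-bis(benzyloxy)-4,4'-dimethoxy-7,7'-dimethyl-[2,2'-binaphthalene]-5,5'-diol F3. Hydrogenolysis of F3 (H2, Pd on carbon) comes back to the route at 18. The same C5–C6 and C6–C7 bonds are made, and no base or free carbene is present.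

**Step 5.** The acylation may be slow at a position that lies meta to the electron-withdrawing sulfonyloxy group and para to bromine, so that thermal fragmentation of the Meldrum's acid to the ketene, and to the acid on work-up, overtakes ring closure. Fallback from 7: deliberate hydrolysis and decarboxylation (pyridine–H2O, 100 °C) would give 3-[3-bromo-5-methoxy-2-(tosyloxy)phenyl]-2-methylpropanoic acid F4. Cyclodehydration of F4 in Eaton's reagent (P2O5 in MeSO3H), which the tosylate and the bromide tolerate, comes back to the route at 8.

**Step 9.** The boronate may lose boron by protonation, or the bromide may be reduced in the hot aqueous base, before transmetalation at the benzyloxy-flanked position takes place, leaving dehalogenated monomer in place of biaryl. Fallback from 10: the boron partner is dispensed with. Reductive homocoupling of bromide 10 alone (NiBr2(PPh3)2 cat., Zn dust, Et4NI, THF, 50 °C), which ketones and benzyl ethers tolerate, comes back to the route at 12; no compound outside the compound list is made (F0).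

**Step 12.** Bromide released in the first hydrogenolysis events may deactivate the catalyst so that benzyl ether cleavage stalls, or the crowded C6–Br bond may be cleaved incompletely. Fallback from 17: the two tasks are separated. Debenzylation with BCl3 and pentamethylbenzene in CH2Cl2 at −78 °C, where the methyl ethers should survive, would give 6,6'-dibromo-4,4'-dimethoxy-7,7'-dimethyl-[2,2'-binaphthalene]-1,1',5,5'-tetrol F5. Hydrodebromination of F5 (H2, Pd on carbon, NaOAc) comes back to the route at 18.

## Further compounds

F1 | step 11 | bis(trimethylsiloxycyclopropane) from 13: a CH2 unit bridges the siloxy-bearing and the methyl-bearing carbon of each indene unit, diastereomer mixture | COc1cc(-c2cc(OC)c3c(c2OCc2ccccc2)CC2(C)CC32O[Si](C)(C)C)c(OCc2ccccc2)c2c1C1(O[Si](C)(C)C)CC1(C)C2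
F2 | step 11 | 1,1'-bis(benzyloxy)-7,7'-dichloro-4,4'-dimethoxy-7,7'-dimethyl-7,7',8,8'-tetrahydro-6H,6'H-[2,2'-binaphthalene]-5,5'-dione, diastereomer mixture | COc1cc(-c2cc(OC)c3c(c2OCc2ccccc2)CC(C)(Cl)CC3=O)c(OCc2ccccc2)c2c1C(=O)CC(C)(Cl)C2
F3 | step 11 | 1,1'-bis(benzyloxy)-4,4'-dimethoxy-7,7'-dimethyl-[2,2'-binaphthalene]-5,5'-diol | COc1cc(-c2cc(OC)c3c(O)cc(C)cc3c2OCc2ccccc2)c(OCc2ccccc2)c2cc(C)cc(O)c12
F4 | step 5 | 3-[3-bromo-5-methoxy-2-(tosyloxy)phenyl]-2-methylpropanoic acid, racemic | COc1cc(Br)c(OS(=O)(=O)c2ccc(C)cc2)c(CC(C)C(=O)O)c1
F0 | step 9 | none | none
F5 | step 12 | 6,6'-dibromo-4,4'-dimethoxy-7,7'-dimethyl-[2,2'-binaphthalene]-1,1',5,5'-tetrol | COc1cc(-c2cc(OC)c3c(O)c(Br)c(C)cc3c2O)c(O)c2cc(C)c(Br)c(O)c12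
A1 | alternative 1 | 5,5'-dimethoxy-3,3'-bifuran | COc1cc(-c2coc(OC)c2)co1
A2 | alternative 1 | 3-(methoxymethoxy)-5-methylbenzyne | COCOC1=CC(C)=CC#C1
A3 | alternative 1 | 4,4'-dimethoxy-5,5'-bis(methoxymethoxy)-7,7'-dimethyl-[2,2'-binaphthalene]-1,1'-diol | COc1cc(-c2cc(OC)c3c(OCOC)cc(C)cc3c2O)c(O)c2cc(C)cc(OCOC)c12
A4 | alternative 2 | pentacarbonyl{[2-(benzyloxy)-4-methylphenyl](methoxy)methylidene}chromium | COC(=[Cr])c1ccc(C)cc1OCc1ccccc1.[C-]#[O+].[C-]#[O+].[C-]#[O+].[C-]#[O+].[C-]#[O+]
A5 | alternative 2 | buta-1,3-diyne | C#CC#C
A6 | alternative 2 | 5,5'-bis(benzyloxy)-4,4'-dimethoxy-7,7'-dimethyl-[2,2'-binaphthalene]-1,1'-diol | COc1cc(-c2cc(OC)c3c(OCc4ccccc4)cc(C)cc3c2O)c(O)c2cc(C)cc(OCc3ccccc3)c12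
A7 | alternative 3 | N,N,N',N'-tetraethyl-5,5'-dimethoxy-2,2'-bis(methoxymethoxy)-3,3'-bis(2-methylprop-2-en-1-yl)-[1,1'-biphenyl]-4,4'-dicarboxamide | COc1cc(-c2cc(OC)c(C(=O)N(CC)CC)c(CC(C)=C)c2OCOC)c(OCOC)c(CC(C)=C)c1C(=O)N(CC)CC
A8 | alternative 3 | 4,4'-dimethoxy-1,1'-bis(methoxymethoxy)-7,7'-dimethyl-[2,2'-binaphthalene]-5,5'-diol | COc1cc(-c2cc(OC)c3c(O)cc(C)cc3c2OCOC)c(OCOC)c2cc(C)cc(O)c12
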